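**Plan**

- Retrosynthesis: the target is cut at C12–C13 (B-alkyl Suzuki coupling of a C9-vinyl decalin with an all-E C13–C22 vinyl iodide). The C8 carbinol goes back through an 8(17)-alkene to a C8 ketone. C5–C10 and C8–C9 are then cut together, and the open chain is cut at C1–C2 and C6=C7.
- Enabling feature: ring B holds the quaternary C10 (methyl) beside C9 (carbon branch) and the oxygenated C8, with C5–C10 as the fusion bond. Rings A and B therefore map onto the [4+2] adduct of a C9=C10 (E)-3-methylenal and a C5=C6–C7=C8 1-silyloxydiene joined by the C1–C4 chain.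
- Forward: enolate alkylation (C1–C2), CBS reduction (C3), cross-metathesis (C6=C7) and silyl dienol ether formation give the trienal, and rings A and B close in one cycloaddition. C6=C7 is then saturated, C11 becomes vinyl, C8 becomes the tertiary alcohol, the chain is coupled, and C3 and the chain end are oxidised last.
- Stereochemistry: C3 (S) comes from the CBS reduction. C5, C8, C9 and C10 come from the E-enal, the E,E-diene and the endo mode, with their absolute sense relayed from C3. The C8 carbinol comes from α-face epoxidation and hydride opening. The E alkenes come from geranyl bromide, syn-carboalumination and E-selective allylic oxidation.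

Key step: step 11

Remark: labdane numbering is used for the decalins (C1–C10 ring carbons, C11/C12 on C9, C17 on C8, C18/C19 on C4, C20 on C10; β is the face of C20). Compounds 1, 4, 10, 23 and 24 are taken as commercial.

**Route**

Step 1
Reactants: 1 prenyl acetate
Product: 2 (2E)-4-hydroxy-3-methylbut-2-en-1-yl acetate
Conditions: SeO2 (0.1 equiv), tBuOOH (70% aq.), salicylic acid (0.1 equiv), CH2Cl2, rt
Reagents that add atoms: selenium dioxide, O=[Se]=O (catalytic oxygen carrier); tert-butyl hydroperoxide, CC(C)(C)OO (terminal oxidant)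
Why: Riley-type allylic oxidation (ene reaction, then [2,3]-shift) should hydroxylate the methyl group trans to the CH2OAc branch, as is usual for prenyl and geranyl esters, giving the E allylic alcohol.

Step 2
Reactants: 2 (2E)-4-hydroxy-3-methylbut-2-en-1-yl acetate
Product: 3 (2E)-4-bromo-3-methylbut-2-en-1-yl acetate
Conditions: CBr4, PPh3, CH2Cl2, 0 °C
Reagents that add atoms: carbon tetrabromide, BrC(Br)(Br)Br
Why: Appel bromination converts the primary allylic alcohol into the bromide under neutral conditions, leaving the acetate and the alkene geometry untouched.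

Step 3
Reactants: 4 2,2-dimethylpent-4-enoic acid
Product: 5 3,3-dimethylhex-5-en-2-one
Conditions: MeLi (2.2 equiv), Et2O, 0 °C → rt; aq. NH4Cl
Reagents that add atoms: methyllithium, [Li]C
Why: Ketone synthesis from a carboxylic acid and an organolithium: the dilithium gem-diolate is stable until work-up, so no tertiary alcohol should form.

Step 4
Reactants: 5 3,3-dimethylhex-5-en-2-one; 3 (2E)-4-bromo-3-methylbut-2-en-1-yl acetate
Product: 7 (2E)-3,7,7-trimethyl-6-oxodeca-2,9-dien-1-yl acetate, via lithium enolate 6 (not isolated)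
Conditions: LiN(iPr)2 (1.05 equiv), THF, −78 °C; then 3, DMPU, −78 → −30 °C
Reagents that add atoms: none
Why: Kinetic enolate alkylation: the pinacolone-type ketone can enolise only at its methyl group, and the lithium enolate should displace the primary allylic bromide (SN2) faster than it attacks the acetate at low temperature.

Step 5
Reactants: 7 (2E)-3,7,7-trimethyl-6-oxodeca-2,9-dien-1-yl acetate
Product: 8 (2E,6S)-6-hydroxy-3,7,7-trimethyldeca-2,9-dien-1-yl acetate
Conditions: (R)-2-methyl-CBS-oxazaborolidine (0.2 equiv), catecholborane (1.8 equiv), toluene, −78 → −40 °C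
Reagents that add atoms: none
Why: Corey–Bakshi–Shibata reduction: the catalyst distinguishes the tert-alkyl from the primary alkyl side of the ketone, and the (R)-catalyst should deliver hydride to give the (S)-carbinol (C3), while catecholborane at low temperature leaves both alkenes and the acetate alone.

Step 6
Reactants: 8 (2E,6S)-6-hydroxy-3,7,7-trimethyldeca-2,9-dien-1-yl acetate
Product: 9 (2E,6S)-6-(tert-butyldimethylsilyloxy)-3,7,7-trimethyldeca-2,9-dien-1-yl acetate
Conditions: tBuMe2SiOTf, 2,6-lutidine, CH2Cl2, −78 → 0 °C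
Reagents that add atoms: tert-butyldimethylsilyl triflate, CC(C)(C)[Si](C)(C)OS(=O)(=O)C(F)(F)F
Why: Silylation with the silyl triflate is the standard way to protect a hindered secondary alcohol next to a quaternary carbon.

Step 7
Reactants: 9 (2E,6S)-6-(tert-butyldimethylsilyloxy)-3,7,7-trimethyldeca-2,9-dien-1-yl acetate; 10 (E)-crotonaldehyde
Product: 11 (2E,6S,9E)-6-(tert-butyldimethylsilyloxy)-3,7,7-trimethyl-11-oxoundeca-2,9-dien-1-yl acetate
Conditions: 10 (5 equiv), second-generation Hoveyda–Grubbs catalyst RuCl2(SIMes)(=CH–C6H4-2-OiPr) (5 mol %), CH2Cl2, 40 °C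
Reagents that add atoms: none
Why: Olefin cross-metathesis of the terminal allyl alkene with an enal partner should give the E-enal, while the trisubstituted allylic-acetate alkene is too hindered and electron-poor to take part.

Step 8
Reactants: 11 (2E,6S,9E)-6-(tert-butyldimethylsilyloxy)-3,7,7-trimethyl-11-oxoundeca-2,9-dien-1-yl acetate
Product: 12 (2E,6S,8E,10E)-6-(tert-butyldimethylsilyloxy)-3,7,7-trimethyl-11-(triethylsilyloxy)undeca-2,8,10-trien-1-yl acetate
Conditions: Et3SiOTf (1.3 equiv), Et3N (2.5 equiv), Et2O, −78 → 0 °C; Et3N-deactivated silica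
Reagents that add atoms: triethylsilyl triflate, CC[Si](CC)(CC)OS(=O)(=O)C(F)(F)F
Why: Soft enolisation (γ-deprotonation of the O-silylated enal) gives the 1-silyloxy-1,3-diene; the quaternary C4 should enforce the E geometry at C5=C6 and the s-trans enal should give the E enol ether.

Step 9
Reactants: 12 (2E,6S,8E,10E)-6-(tert-butyldimethylsilyloxy)-3,7,7-trimethyl-11-(triethylsilyloxy)undeca-2,8,10-trien-1-yl acetate
Product: 13 (2E,6S,8E,10E)-6-(tert-butyldimethylsilyloxy)-3,7,7-trimethyl-11-(triethylsilyloxy)undeca-2,8,10-trien-1-ol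
Conditions: iBu2AlH (2.5 equiv), CH2Cl2, −78 °C; aq. KNaC4H4O6 (sodium potassium tartrate)
Reagents that add atoms: none
Why: Reductive cleavage of the acetate with a hydride reagent avoids the protic base or acid that would hydrolyse the silyl dienol ether, and the tartrate work-up stays near neutral.

Step 10
Reactants: 13 (2E,6S,8E,10E)-6-(tert-butyldimethylsilyloxy)-3,7,7-trimethyl-11-(triethylsilyloxy)undeca-2,8,10-trien-1-ol
Product: 14 (2E,6S,8E,10E)-6-(tert-butyldimethylsilyloxy)-3,7,7-trimethyl-11-(triethylsilyloxy)undeca-2,8,10-trienal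
Conditions: MnO2 (20 equiv), CH2Cl2, rt; filtered and used at once
Reagents that add atoms: none
Why: MnO2 oxidation is selective for the allylic alcohol, keeps the E geometry of the trisubstituted alkene, and is neutral and heterogeneous, so both silyl ethers should survive.

Step 11
Reactants: 14 (2E,6S,8E,10E)-6-(tert-butyldimethylsilyloxy)-3,7,7-trimethyl-11-(triethylsilyloxy)undeca-2,8,10-trienal
Product: 15 3β-(tert-butyldimethylsilyloxy)-8β-(triethylsilyloxy)-12,13,14,15,16,17-hexanorlabd-6-en-11-al (trans-decalin; 5α-H; 9α-H; 10β-CH3)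
Conditions: Me2AlCl (1.2 equiv), CH2Cl2 (0.005 M), −78 → −30 °C; Et3N, then aq. NaHCO3
Reagents that add atoms: none
Why: Me2AlCl binds the formyl oxygen and lowers the LUMO of the C9=C10 enal, which should then undergo a concerted, asynchronous intramolecular [4+2] cycloaddition with the electron-rich silyloxydiene (C5–C10 leading, C8–C9 following), the oxygen-bearing diene terminus C8 joining the formyl-bearing C9 as the electronic match requires. The closest known reaction type is the Me2AlCl-promoted intramolecular Diels–Alder reaction of (2E,8E,10E)-undeca-2,8,10-trienals, which gives trans-fused decalin carbaldehydes through the formyl-endo transition state. Ring A closes in the fused mode through the four-carbon tether C1–C4 in a chair-like arrangement as C5–C10 forms, and ring B is the cyclohexene of the [4+2] itself, completed by C8–C9. The E-enal places the formyl group and the C10 methyl cis (C9, C10), the endo orientation with the 8E diene geometry puts H-5 anti to the C10 methyl (C5, trans fusion), and the 10E enol ether puts the C8 silyloxy group cis to the formyl group (C8); the absolute sense of all four follows from C3, whose silyloxy group takes the equatorial site of the chair-like tether. The step needs endo over exo selectivity and one diene face: the aluminium complex raises the endo preference and allows low temperature, the C4 gem-dimethyl group pre-folds the tether, and the C3 substituent discriminates the faces. The reagent also consumes adventitious protic acid, which protects the silyl dienol ether.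

Step 12
Reactants: 15 3β-(tert-butyldimethylsilyloxy)-8β-(triethylsilyloxy)-12,13,14,15,16,17-hexanorlabd-6-en-11-al
Product: 16 3β-(tert-butyldimethylsilyloxy)-8β-(triethylsilyloxy)-12,13,14,15,16,17-hexanorlabdan-11-al
Conditions: H2 (1 atm), 5% Pt/C, EtOAc, rt
Reagents that add atoms: none
Why: Heterogeneous hydrogenation saturates the cis-disubstituted ring alkene; platinum rather than palladium should limit hydrogenolysis or migration at the allylic silyl ether, and the hindered aldehyde reduces far more slowly.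

Step 13
Reactants: 16 3β-(tert-butyldimethylsilyloxy)-8β-(triethylsilyloxy)-12,13,14,15,16,17-hexanorlabdan-11-al
Product: 17 3β-(tert-butyldimethylsilyloxy)-8β-(triethylsilyloxy)-13,14,15,16,17-pentanorlabd-11-ene
Conditions: Ph3PCH3Br, KN(SiMe3)2, THF, 0 °C; then 16, −78 → 0 °C
Reagents that add atoms: methyltriphenylphosphonium bromide, C[P+](c1ccccc1)(c1ccccc1)c1ccccc1.[Br-]
Why: Wittig methylenation: the unstabilised ylide should add to the formyl group faster than it removes the hindered axial H-9, the equatorial C9 substituent is the stable epimer, and silyloxide is a poor leaving group for β-elimination.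

Step 14
Reactants: 17 3β-(tert-butyldimethylsilyloxy)-8β-(triethylsilyloxy)-13,14,15,16,17-pentanorlabd-11-ene
Product: 18 3β-(tert-butyldimethylsilyloxy)-13,14,15,16,17-pentanorlabd-11-en-8β-ol
Conditions: PPTS (0.2 equiv), MeOH/CH2Cl2, 0 °C → rt
Reagents that add atoms: none
Why: Acid-catalysed methanolysis removes the triethylsilyl ether far faster than the tert-butyldimethylsilyl ether at the neopentyl C3 position.

Step 15
Reactants: 18 3β-(tert-butyldimethylsilyloxy)-13,14,15,16,17-pentanorlabd-11-en-8β-ol
Product: 19 3β-(tert-butyldimethylsilyloxy)-13,14,15,16,17-pentanorlabd-11-en-8-one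
Conditions: Dess–Martin periodinane, NaHCO3, CH2Cl2, 0 °C → rt
Reagents that add atoms: none
Why: Dess–Martin oxidation of the axial secondary alcohol is buffered and non-basic, so the vinyl group should not move into conjugation with the new ketone.

Step 16
Reactants: 19 3β-(tert-butyldimethylsilyloxy)-13,14,15,16,17-pentanorlabd-11-en-8-one
Product: 20 3β-(tert-butyldimethylsilyloxy)-13,14,15,16-tetranorlabda-8(17),11-diene
Conditions: Zn, CH2Br2, TiCl4, THF, 0 °C (pre-formed reagent); then 19, CH2Cl2, rt
Reagents that add atoms: dibromomethane, BrCBr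
Why: Takai–Lombardo methylenation (gem-dizinc/titanium methylidene) converts hindered, enolisable ketones without base, so C9 should keep its configuration and the vinyl group its position.

Step 17
Reactants: 20 3β-(tert-butyldimethylsilyloxy)-13,14,15,16-tetranorlabda-8(17),11-diene
Product: 21 3β-(tert-butyldimethylsilyloxy)-8α,17-epoxy-13,14,15,16-tetranorlabd-11-ene
Conditions: mCPBA (1.05 equiv), NaHCO3, CH2Cl2, −20 → 0 °C
Reagents that add atoms: 3-chloroperoxybenzoic acid, O=C(OO)c1cccc(Cl)c1
Why: Prilezhaev epoxidation should prefer the more nucleophilic 1,1-disubstituted alkene over the vinyl group and attack from the α face, because the axial C20 methyl blocks the β face, as is usual for labd-8(17)-enes.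

Step 18
Reactants: 21 3β-(tert-butyldimethylsilyloxy)-8α,17-epoxy-13,14,15,16-tetranorlabd-11-ene
Product: 22 3β-(tert-butyldimethylsilyloxy)-13,14,15,16-tetranorlabd-11-en-8α-ol
Conditions: LiAlH4, THF, 0 °C → reflux
Reagents that add atoms: none
Why: Hydride opening of the spiro-epoxide (SN2 at the primary C17) leaves the C8–O bond intact, so the α-oxygen becomes the 8α-hydroxyl and C17 the 8β-methyl.

Step 19
Reactants: 23 geranyl bromide; 24 1-(trimethylsilyl)propyne
Product: 27 (5E)-6,10-dimethylundeca-5,9-dien-1-yne, via lithiated silylpropyne 25 (not isolated), via silylated enyne 26 (not isolated)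
Conditions: 24, nBuLi, THF, −78 °C; 23, −78 → 0 °C; then K2CO3, MeOH, rt
Reagents that add atoms: none
Why: SN2 alkylation of the propargylic lithium reagent (the silyl group blocks the alkyne terminus and suppresses allene formation) followed by base-catalysed methanolysis of the alkynylsilane is the standard route to this 1,5-enyne with the 5E alkene carried over from geranyl bromide.

Step 20
Reactants: 27 (5E)-6,10-dimethylundeca-5,9-dien-1-yne
Product: 29 (1E,5E)-1-iodo-2,6,10-trimethylundeca-1,5,9-triene, via vinylalane 28 (not isolated)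
Conditions: AlMe3 (2 equiv), Cp2ZrCl2 (0.2 equiv), CH2Cl2, 0 °C → rt; then I2, THF, −30 → 0 °C
Reagents that add atoms: trimethylaluminium, C[Al](C)C; iodine, II
Why: Negishi zirconium-catalysed carboalumination adds methyl and aluminium syn across the terminal alkyne with aluminium at the terminus, and iodinolysis with retention gives the E vinyl iodide (future 13E alkene).

Step 21
Reactants: 29 (1E,5E)-1-iodo-2,6,10-trimethylundeca-1,5,9-triene
Product: 30 (2E,6E,10E)-11-iodo-2,6,10-trimethylundeca-2,6,10-trien-1-ol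
Conditions: SeO2 (0.1 equiv), tBuOOH (70% aq.), salicylic acid (0.1 equiv), CH2Cl2, 0 °C → rt
Reagents that add atoms: selenium dioxide, O=[Se]=O (catalytic oxygen carrier); tert-butyl hydroperoxide, CC(C)(C)OO (terminal oxidant)
Why: Riley-type allylic oxidation should select the E-methyl of the terminal isopropylidene group, the most accessible and electron-rich alkene (the iodoalkene is deactivated), as in farnesyl systems.

Step 22
Reactants: 22 3β-(tert-butyldimethylsilyloxy)-13,14,15,16-tetranorlabd-11-en-8α-ol; 30 (2E,6E,10E)-11-iodo-2,6,10-trimethylundeca-2,6,10-trien-1-ol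
Product: 32 (2E,6E,10E)-13-[(1R,2R,4aR,6S,8aS)-6-(tert-butyldimethylsilyloxy)-2-hydroxy-2,5,5,8a-tetramethyldecahydronaphthalen-1-yl]-2,6,10-trimethyltrideca-2,6,10-trien-1-ol, via alkylborane 31 (not isolated)
Conditions: 9-BBN (2.5 equiv), THF, rt → 50 °C; then 3 M aq. Cs2CO3, 30, Pd(dppf)Cl2 (10 mol %), AsPh3 (10 mol %), DMF, rt
Reagents that add atoms: none
Why: Anti-Markovnikov hydroboration of the vinyl group and B-alkyl Suzuki–Miyaura coupling (oxidative addition of the vinyl iodide to zerovalent palladium, transmetalation of the primary alkyl group, retention of alkene geometry) should form C12–C13 with the 13E alkene and tolerate the free hydroxyl groups.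

Step 23
Reactants: 32 the silyl ether from step 22
Product: 33 (2E,6E,10E)-13-[(1R,2R,4aR,6S,8aS)-2,6-dihydroxy-2,5,5,8a-tetramethyldecahydronaphthalen-1-yl]-2,6,10-trimethyltrideca-2,6,10-trien-1-ol
Conditions: Bu4NF, THF, 60 °C
Reagents that add atoms: none
Why: Fluoride-mediated desilylation removes the hindered C3 silyl ether on warming without touching the tertiary alcohol or the trisubstituted alkenes.

Step 24
Reactants: 33 the triol from step 23
Product: 34 (2E,6E,10E)-13-[(1R,2R,4aR,8aS)-2-hydroxy-2,5,5,8a-tetramethyl-6-oxodecahydronaphthalen-1-yl]-2,6,10-trimethyltrideca-2,6,10-trienal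
Conditions: Dess–Martin periodinane (3 equiv), NaHCO3, CH2Cl2, 0 °C → rt
Reagents that add atoms: none
Why: Dess–Martin oxidation converts the secondary C3 alcohol to the ketone and the primary allylic alcohol to the E-enal in one operation, while the tertiary C8 alcohol cannot be oxidised and no stereocentre lies α to the new ketone.

Step 25
Reactants: 34 the keto enal from step 24
Product: 35 (2E,6E,10E)-13-[(1R,2R,4aR,8aS)-2-hydroxy-2,5,5,8a-tetramethyl-6-oxodecahydronaphthalen-1-yl]-2,6,10-trimethyltrideca-2,6,10-trienoic acid (CNP0141897.3)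
Conditions: NaClO2, NaH2PO4, 2-methylbut-2-ene, tBuOH/H2O, 0 °C → rt
Reagents that add atoms: sodium chlorite, [Na+].[O-]Cl=O
Why: Pinnick oxidation converts the enal to the acid with retention of the 21E geometry, and the alkene scavenger should keep hypochlorous acid away from the three trisubstituted alkenes.

**Compound list**

1 | prenyl acetate (3-methylbut-2-en-1-yl acetate) | CC(C)=CCOC(C)=O | starting material
2 | (2E)-4-hydroxy-3-methylbut-2-en-1-yl acetate | CC(=O)OC/C=C(\C)CO | intermediate
3 | (2E)-4-bromo-3-methylbut-2-en-1-yl acetate | CC(=O)OC/C=C(\C)CBr | intermediate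
4 | 2,2-dimethylpent-4-enoic acid | C=CCC(C)(C)C(=O)O | starting material
5 | 3,3-dimethylhex-5-en-2-one | CC(=O)C(C)(C)CC=C | intermediate
6 | lithium 3,3-dimethylhexa-1,5-dien-2-olate (lithium enolate of 5) | [Li]OC(=C)C(C)(C)CC=C | intermediate
7 | (2E)-3,7,7-trimethyl-6-oxodeca-2,9-dien-1-yl acetate | CC(=O)OC/C=C(\C)CCC(=O)C(C)(C)CC=C | intermediate
8 | (2E,6S)-6-hydroxy-3,7,7-trimethyldeca-2,9-dien-1-yl acetate | CC(=O)OC/C=C(\C)CC[C@H](O)C(C)(C)CC=C | intermediate
9 | (2E,6S)-6-(tert-butyldimethylsilyloxy)-3,7,7-trimethyldeca-2,9-dien-1-yl acetate | CC(=O)OC/C=C(\C)CC[C@H](O[Si](C)(C)C(C)(C)C)C(C)(C)CC=C | intermediate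
10 | (E)-crotonaldehyde | C/C=C/C=O | starting material
11 | (2E,6S,9E)-6-(tert-butyldimethylsilyloxy)-3,7,7-trimethyl-11-oxoundeca-2,9-dien-1-yl acetate | CC(=O)OC/C=C(\C)CC[C@H](O[Si](C)(C)C(C)(C)C)C(C)(C)C/C=C/C=O | intermediate
12 | (2E,6S,8E,10E)-6-(tert-butyldimethylsilyloxy)-3,7,7-trimethyl-11-(triethylsilyloxy)undeca-2,8,10-trien-1-yl acetate | CC(=O)OC/C=C(\C)CC[C@H](O[Si](C)(C)C(C)(C)C)C(C)(C)/C=C/C=C/O[Si](CC)(CC)CC | intermediate
13 | (2E,6S,8E,10E)-6-(tert-butyldimethylsilyloxy)-3,7,7-trimethyl-11-(triethylsilyloxy)undeca-2,8,10-trien-1-ol | OC/C=C(\C)CC[C@H](O[Si](C)(C)C(C)(C)C)C(C)(C)/C=C/C=C/O[Si](CC)(CC)CC | intermediate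
14 | (2E,6S,8E,10E)-6-(tert-butyldimethylsilyloxy)-3,7,7-trimethyl-11-(triethylsilyloxy)undeca-2,8,10-trienal | O=C/C=C(\C)CC[C@H](O[Si](C)(C)C(C)(C)C)C(C)(C)/C=C/C=C/O[Si](CC)(CC)CC | intermediate
15 | 3β-(tert-butyldimethylsilyloxy)-8β-(triethylsilyloxy)-12,13,14,15,16,17-hexanorlabd-6-en-11-al | O=C[C@@H]1[C@@]2(C)CC[C@H](O[Si](C)(C)C(C)(C)C)C(C)(C)[C@@H]2C=C[C@@H]1O[Si](CC)(CC)CC | intermediate
16 | 3β-(tert-butyldimethylsilyloxy)-8β-(triethylsilyloxy)-12,13,14,15,16,17-hexanorlabdan-11-al | O=C[C@@H]1[C@@]2(C)CC[C@H](O[Si](C)(C)C(C)(C)C)C(C)(C)[C@@H]2CC[C@@H]1O[Si](CC)(CC)CC | intermediate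
17 | 3β-(tert-butyldimethylsilyloxy)-8β-(triethylsilyloxy)-13,14,15,16,17-pentanorlabd-11-ene | C=C[C@@H]1[C@@]2(C)CC[C@H](O[Si](C)(C)C(C)(C)C)C(C)(C)[C@@H]2CC[C@@H]1O[Si](CC)(CC)CC | intermediate
18 | 3β-(tert-butyldimethylsilyloxy)-13,14,15,16,17-pentanorlabd-11-en-8β-ol | C=C[C@@H]1[C@@]2(C)CC[C@H](O[Si](C)(C)C(C)(C)C)C(C)(C)[C@@H]2CC[C@@H]1O | intermediate
19 | 3β-(tert-butyldimethylsilyloxy)-13,14,15,16,17-pentanorlabd-11-en-8-one | C=C[C@@H]1[C@@]2(C)CC[C@H](O[Si](C)(C)C(C)(C)C)C(C)(C)[C@@H]2CCC1=O | intermediate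
20 | 3β-(tert-butyldimethylsilyloxy)-13,14,15,16-tetranorlabda-8(17),11-diene | C=C[C@@H]1[C@@]2(C)CC[C@H](O[Si](C)(C)C(C)(C)C)C(C)(C)[C@@H]2CCC1=C | intermediate
21 | 3β-(tert-butyldimethylsilyloxy)-8α,17-epoxy-13,14,15,16-tetranorlabd-11-ene | C=C[C@@H]1[C@@]2(C)CC[C@H](O[Si](C)(C)C(C)(C)C)C(C)(C)[C@@H]2CC[C@@]1(C3)O3 | intermediate
22 | 3β-(tert-butyldimethylsilyloxy)-13,14,15,16-tetranorlabd-11-en-8α-ol | C=C[C@@H]1[C@@]2(C)CC[C@H](O[Si](C)(C)C(C)(C)C)C(C)(C)[C@@H]2CC[C@@]1(C)O | intermediate
23 | geranyl bromide ((2E)-1-bromo-3,7-dimethylocta-2,6-diene) | CC(C)=CCC/C(C)=C/CBr | starting material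
24 | 1-(trimethylsilyl)propyne | CC#C[Si](C)(C)C | starting material
25 | 3-lithio-1-(trimethylsilyl)propyne | [Li]CC#C[Si](C)(C)C | intermediate
26 | [(5E)-6,10-dimethylundeca-5,9-dien-1-yn-1-yl]trimethylsilane | CC(C)=CCC/C(C)=C/CCC#C[Si](C)(C)C | intermediate
27 | (5E)-6,10-dimethylundeca-5,9-dien-1-yne | CC(C)=CCC/C(C)=C/CCC#C | intermediate
28 | dimethyl[(1E,5E)-2,6,10-trimethylundeca-1,5,9-trien-1-yl]alane | CC(C)=CCC/C(C)=C/CC/C(C)=C/[Al](C)C | intermediate
29 | (1E,5E)-1-iodo-2,6,10-trimethylundeca-1,5,9-triene | CC(C)=CCC/C(C)=C/CC/C(C)=C/I | intermediate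
30 | (2E,6E,10E)-11-iodo-2,6,10-trimethylundeca-2,6,10-trien-1-ol | OC/C(C)=C/CC/C(C)=C/CC/C(C)=C/I | intermediate
31 | B-[3β-(tert-butyldimethylsilyloxy)-8α-hydroxy-13,14,15,16-tetranorlabdan-12-yl]-9-borabicyclo[3.3.1]nonane | C1CC2CCCC(C1)B2CC[C@@H]3[C@@]4(C)CC[C@H](O[Si](C)(C)C(C)(C)C)C(C)(C)[C@@H]4CC[C@@]3(C)O | intermediate
32 | (2E,6E,10E)-13-[(1R,2R,4aR,6S,8aS)-6-(tert-butyldimethylsilyloxy)-2-hydroxy-2,5,5,8a-tetramethyldecahydronaphthalen-1-yl]-2,6,10-trimethyltrideca-2,6,10-trien-1-ol | OC/C(C)=C/CC/C(C)=C/CC/C(C)=C/CC[C@@H]1[C@@]2(C)CC[C@H](O[Si](C)(C)C(C)(C)C)C(C)(C)[C@@H]2CC[C@@]1(C)O | intermediate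
33 | (2E,6E,10E)-13-[(1R,2R,4aR,6S,8aS)-2,6-dihydroxy-2,5,5,8a-tetramethyldecahydronaphthalen-1-yl]-2,6,10-trimethyltrideca-2,6,10-trien-1-ol | OC/C(C)=C/CC/C(C)=C/CC/C(C)=C/CC[C@@H]1[C@@]2(C)CC[C@H](O)C(C)(C)[C@@H]2CC[C@@]1(C)O | intermediate
34 | (2E,6E,10E)-13-[(1R,2R,4aR,8aS)-2-hydroxy-2,5,5,8a-tetramethyl-6-oxodecahydronaphthalen-1-yl]-2,6,10-trimethyltrideca-2,6,10-trienal | O=C/C(C)=C/CC/C(C)=C/CC/C(C)=C/CC[C@@H]1[C@@]2(C)CCC(=O)C(C)(C)[C@@H]2CC[C@@]1(C)O | intermediate
35 | (2E,6E,10E)-13-[(1R,2R,4aR,8aS)-2-hydroxy-2,5,5,8a-tetramethyl-6-oxodecahydronaphthalen-1-yl]-2,6,10-trimethyltrideca-2,6,10-trienoic acid (CNP0141897.3) | OC(=O)/C(C)=C/CC/C(C)=C/CC/C(C)=C/CC[C@@H]1[C@@]2(C)CCC(=O)C(C)(C)[C@@H]2CC[C@@]1(C)O | target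

**Step count and risks**

Total step count: 25. Longest linear sequence: 21 steps (1, 2, 4–18, 22–25).

Steps most likely to fail:

1. Step 11. The β,β-disubstituted enal may react slowly, the aluminium halide may desilylate or oligomerise the dienol ether before cycloaddition, and the C3 silyloxy group may discriminate the diene faces only weakly. The fallback moves activation and face selection from the substrate to the reagent. Trienal 14 is cyclised with a chiral cationic oxazaborolidine (o-tolyl-CBS-oxazaborolidine protonated by HNTf2, 0.2 equiv, CH2Cl2, −78 °C). This is a known catalyst class for Diels–Alder reactions of enals, intramolecular cases and silyloxydienes included. The catalyst enantiomer matched to C3 is chosen by trial. The fallback sets out from 14 and comes back at 15, with no new compound (F0).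

2. Step 7. The ruthenium alkylidene formed at the terminal alkene may close onto the trisubstituted C9=C10 alkene (seven-membered ring, loss of the allyl acetate end) instead of undergoing cross-metathesis. The fallback runs the metathesis at the ketone stage, where no second alkene is present. It sets out from 5 (with 3) and comes back at 11.
   - Ketone 5 and acrolein diethyl acetal undergo cross-metathesis (same ruthenium catalyst, CH2Cl2, 40 °C) to (5E)-7,7-diethoxy-3,3-dimethylhept-5-en-2-one F1.
   - Its lithium enolate (LiN(iPr)2, THF, −78 °C) is alkylated with 3 to (2E,9E)-11,11-diethoxy-3,7,7-trimethyl-6-oxoundeca-2,9-dien-1-yl acetate F2.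
   - CBS reduction as in step 5 gives (2E,6S,9E)-11,11-diethoxy-6-hydroxy-3,7,7-trimethylundeca-2,9-dien-1-yl acetate F3.
   - Silylation (tBuMe2SiOTf, 2,6-lutidine, CH2Cl2, −78 °C) gives (2E,6S,9E)-6-(tert-butyldimethylsilyloxy)-11,11-diethoxy-3,7,7-trimethylundeca-2,9-dien-1-yl acetate F4.
   - Mild hydrolysis of the allylic acetal (PPTS, acetone/H2O, rt) gives 11.

3. Step 17. The peracid may also epoxidise the vinyl group or attack the β face of the exocyclic alkene. The fallback replaces the polar oxygen transfer and hydride opening by a radical hydration. Diene 20 is treated with Mn(dpm)3 (cat.), PhSiH3 and O2 in iPrOH/CH2Cl2 at 0 °C, then PPh3 (Mukaiyama hydration). Hydrogen-atom transfer to the 1,1-disubstituted alkene should give the tertiary C8 radical, which should take up oxygen from the open α face. The fallback sets out from 20 and comes back at 22, passing over 21, with no new compound (F0).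

Further compounds
F0 | step 11 | none | none
F1 | step 7 | (5E)-7,7-diethoxy-3,3-dimethylhept-5-en-2-one | CC(=O)C(C)(C)C/C=C/C(OCC)OCC
F2 | step 7 | (2E,9E)-11,11-diethoxy-3,7,7-trimethyl-6-oxoundeca-2,9-dien-1-yl acetate | CC(=O)OC/C=C(\C)CCC(=O)C(C)(C)C/C=C/C(OCC)OCC
F3 | step 7 | (2E,6S,9E)-11,11-diethoxy-6-hydroxy-3,7,7-trimethylundeca-2,9-dien-1-yl acetate | CC(=O)OC/C=C(\C)CC[C@H](O)C(C)(C)C/C=C/C(OCC)OCC
F4 | step 7 | (2E,6S,9E)-6-(tert-butyldimethylsilyloxy)-11,11-diethoxy-3,7,7-trimethylundeca-2,9-dien-1-yl acetate | CC(=O)OC/C=C(\C)CC[C@H](O[Si](C)(C)C(C)(C)C)C(C)(C)C/C=C/C(OCC)OCC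
F0 | step 17 | none | none
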